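**Strategy.** Labdane-type numbering is used (remark below). The lactone C2(=O)–O–C8 of the 2-oxabicyclo[3.3.1]nonanone is read as a Baeyer–Villiger retron. C8 then becomes the α-carbon of a C2 cyclopentanone, and C6/C2 a 1,4-diketone. The key step forges C7–C8 by intramolecular oxidative coupling of two enol silanes (the C2=C8 cyclopentenyl silyl ether and the C6=C7 silyl ether of a methyl ketone). It closes the carbocycle C5–C10 as a bicyclo[3.2.1]octane-2,6-dione and sets the C8 quaternary centre. The precursor is a monocyclic bis(silyl enol ether) made from 3-methylcyclopentenone by CBS reduction, Ireland–Claisen rearrangement (C5–C10) and copper-mediated conjugate addition (C9–C11).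

Key step: step 10

Remark 1: atom labels follow 2,3-seco-labdane numbering: C1H2–C2(=O)–O is the lactone arm on C10, C3 the free carboxyl carbon, C4 the CMe2 carbon, C5–C10 the carbocycle, C11–C15 the chain on C9 with C16 the methyl on C13, C17 and C20 the methyls on C8 and C10; the target is then 5R,6R,8S,9S,10R,11S,13R.

Remark 2: C5 is formed without control in step 4 and is set in step 11; intermediates 8–14 and 16–18 are therefore C5 epimer mixtures and their SMILES leave C5 open.

**Step 1**
Reactants: 1 3-methylcyclopent-2-en-1-one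
Product: 2 (1R)-3-methylcyclopent-2-en-1-ol
Conditions: (S)-2-methyl-CBS-oxazaborolidine (10 mol%), BH3·SMe2, THF, −20 °C
Reagents that add atoms: none
Why: Corey–Bakshi–Shibata reduction, in which the catalyst tells the alkenyl flank from the CH2 flank of the enone and delivers hydride to give the R carbinol (the later C8), the centre from which C10 is relayed.

**Step 2**
Reactants: 2 (1R)-3-methylcyclopent-2-en-1-ol; 3 bromoacetyl bromide
Product: 4 (1R)-3-methylcyclopent-2-en-1-yl bromoacetate
Conditions: pyridine, CH2Cl2, −78 → 0 °C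
Reagents that add atoms: none
Why: O-acylation of the allylic alcohol by an acid bromide under base, which leaves the ionisable allylic C–O bond and its configuration untouched.

**Step 3**
Reactants: 4 (1R)-3-methylcyclopent-2-en-1-yl bromoacetate; 5 benzyl 2-methylpropanoate
Product: 6 1-benzyl 4-[(1R)-3-methylcyclopent-2-en-1-yl] 2,2-dimethylbutanedioate
Conditions: LiN(i-Pr)2, 5, THF, −78 °C; then 4, −78 → −20 °C
Reagents that add atoms: none
Why: SN2 alkylation of a fully substituted ester enolate by an α-bromo ester, which builds the C3–C4(Me2)–C5–C6 succinate unit without forming a stereocentre.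

**Step 4**
Reactants: 6 1-benzyl 4-[(1R)-3-methylcyclopent-2-en-1-yl] 2,2-dimethylbutanedioate
Product: 9 4-(benzyloxy)-3,3-dimethyl-2-[(1S)-1-methylcyclopent-2-en-1-yl]-4-oxobutanoic acid, via silyl ketene acetal 7 (not isolated), via trimethylsilyl ester 8 (not isolated)
Conditions: LiN(i-Pr)2, Me3SiCl, THF/HMPA, −78 °C; then 60 °C; aqueous HCl work-up
Reagents that add atoms: none
Why: Ireland–Claisen rearrangement, in which only C5 can be enolised (C4 is quaternary) and the suprafacial [3,3] shift forms C5–C10 on the face that carried oxygen, so the R carbinol is relayed into the quaternary centre C10 while the alkene moves to C8=C9.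

**Step 5**
Reactants: 9 4-(benzyloxy)-3,3-dimethyl-2-[(1S)-1-methylcyclopent-2-en-1-yl]-4-oxobutanoic acid
Product: 11 benzyl 2,2-dimethyl-3-[(1S)-1-methylcyclopent-2-en-1-yl]-4-oxopentanoate, via acid chloride 10 (not isolated)
Conditions: 1-chloro-N,N,2-trimethylprop-1-en-1-amine, CH2Cl2, 0 °C; then MeMgBr, Fe(acac)3 (3 mol%), THF, −78 °C
Reagents that add atoms: methylmagnesium bromide, C[Mg]Br
Why: Neutral acid chloride formation followed by iron-catalysed acylation of a Grignard reagent, which stops at the methyl ketone (C6=O, C7H3) and spares the hindered benzyl ester.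

**Step 6**
Reactants: 11 benzyl 2,2-dimethyl-3-[(1S)-1-methylcyclopent-2-en-1-yl]-4-oxopentanoate
Product: 12 benzyl 2,2-dimethyl-3-[(1S)-1-methyl-4-oxocyclopent-2-en-1-yl]-4-oxopentanoate
Conditions: CrO3, 3,5-dimethylpyrazole, CH2Cl2, −20 °C
Reagents that add atoms: chromium trioxide, O=[Cr](=O)=O
Why: Allylic oxidation of a cyclopentene to the cyclopentenone, regioselective because C2 is the only allylic CH2 (the other allylic position is the quaternary C10).

**Step 7**
Reactants: 12 benzyl 2,2-dimethyl-3-[(1S)-1-methyl-4-oxocyclopent-2-en-1-yl]-4-oxopentanoate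
Product: 13 benzyl 3-[(1R)-3-iodo-1-methyl-4-oxocyclopent-2-en-1-yl]-2,2-dimethyl-4-oxopentanoate
Conditions: I2, pyridine, CH2Cl2, rt
Reagents that add atoms: iodine, II
Why: α-Iodination of an enone by conjugate addition of pyridine, iodination of the enolate and elimination, which places the halogen on C8 (the descriptor at C10 changes only through the priority of iodine).

**Step 8**
Reactants: 13 benzyl 3-[(1R)-3-iodo-1-methyl-4-oxocyclopent-2-en-1-yl]-2,2-dimethyl-4-oxopentanoate
Product: 14 benzyl 3-[(1S)-1,3-dimethyl-4-oxocyclopent-2-en-1-yl]-2,2-dimethyl-4-oxopentanoate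
Conditions: Me4Sn, PdCl2(PhCN)2 (5 mol%), AsPh3, CuI, N-methylpyrrolidone, 80 °C
Reagents that add atoms: tetramethylstannane, C[Sn](C)(C)C
Why: Stille coupling of a 2-iodoenone with tetramethyltin, which introduces the C17 methyl on C8.

**Step 9**
Reactants: 14 benzyl 3-[(1S)-1,3-dimethyl-4-oxocyclopent-2-en-1-yl]-2,2-dimethyl-4-oxopentanoate; 15 (chloromethyl)dimethylphenylsilane
Product: 17 benzyl 3-[(1R,2R)-2-[(dimethylphenylsilyl)methyl]-1,3-dimethyl-4-(trimethylsilyloxy)cyclopent-3-en-1-yl]-2,2-dimethyl-4-(trimethylsilyloxy)pent-4-enoate, via mono silyl enol ether 16 (not isolated)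
Conditions: 15, Mg, THF (Grignard reagent); CuBr·SMe2 (10 mol%), Me3SiCl, HMPA, THF, −78 °C, then 14; then LiN(i-Pr)2, −78 °C; non-aqueous work-up
Reagents that add atoms: chlorotrimethylsilane, C[Si](C)(C)Cl
Why: Copper-catalysed conjugate addition of a silylmethyl Grignard reagent (masked hydroxymethyl, C11), which attacks C9 anti to the bulky C5 branch on the neighbouring quaternary C10 and is trapped regiospecifically as the C2=C8 enol silane, after which kinetic deprotonation of the methyl ketone with Me3SiCl present gives the terminal C6=C7 enol silane.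

**Step 10**
Reactants: 17 benzyl 3-[(1R,2R)-2-[(dimethylphenylsilyl)methyl]-1,3-dimethyl-4-(trimethylsilyloxy)cyclopent-3-en-1-yl]-2,2-dimethyl-4-(trimethylsilyloxy)pent-4-enoate
Product: 18 bicyclo[3.2.1]octane-2,6-dione with 8-Me, 10-Me, 9-CH2SiMe2Ph and 5-C(CH3)2CO2Bn (8S,9R,10R; C5 epimers)
Conditions: (NH4)2Ce(NO3)6 (2.2 equiv), NaHCO3, MeCN, −30 °C, high dilution
Reagents that add atoms: none
Why: Tetravalent cerium oxidises the more electron-rich, tetrasubstituted C2=C8 enol silane by one electron, loss of the silyl group gives a tertiary α-keto radical at C8 that adds to the unsubstituted terminus C7 of the C6 enol silane, and a second oxidation with desilylation of the α-siloxy radical delivers the C2,C6-diketone. The closest known reaction type is the oxidative coupling of silyl enol ethers (or enolates) to 1,4-diketones, including intramolecular cases. The six-membered carbocycle C5–C6–C7–C8–C9–C10 closes in the 6-endo-trig mode at the enol ether terminus, which is polarity-matched and gives a stabilised α-oxy radical, whereas 5-exo attack at C6 would give a primary radical. The new quaternary stereocentre C8 is fixed by the substrate, because the C5–C6–C7 tether on C10 can reach C8 only on the cyclopentane face that carries C5, so C7 is bonded cis to C5 and C17 ends cis to C20 and C11. The step needs cross- over homo-coupling and ring closure over intermolecular coupling, which the regiospecific enol silanes of step 9, the tether and high dilution secure, while NaHCO3 protects the enol silanes from acid. No other stereocentre is touched and C5 remains an epimer mixture.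

**Step 11**
Reactants: 18 bicyclo[3.2.1]octane-2,6-dione (C5 epimers)
Product: 19 bicyclo[3.2.1]octane-2,6-dione with 8-Me, 10-Me, 9-CH2SiMe2Ph and 5-C(CH3)2CO2Bn (5R,8S,9R,10R)
Conditions: DBU, toluene, 80 °C
Reagents that add atoms: none
Why: Base-mediated epimerisation α to the C6 ketone under thermodynamic control, in which the tert-alkyl group on C5 settles equatorial on the chair cyclohexanone, away from the syn-axial H7 and H9, which is the 5R configuration.

**Step 12**
Reactants: 19 bicyclo[3.2.1]octane-2,6-dione (5R,8S,9R,10R)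
Product: 21 6-(tert-butyldimethylsilyloxy)bicyclo[3.2.1]octan-2-one with 8-Me, 10-Me, 9-CH2SiMe2Ph and 5-C(CH3)2CO2Bn (5R,6R,8S,9R,10R), via C6 alcohol 20 (not isolated)
Conditions: LiBH(s-Bu)3 (1.1 equiv), THF, −78 °C; then t-BuMe2SiOTf, 2,6-lutidine, −78 → 0 °C
Reagents that add atoms: tert-butyldimethylsilyl trifluoromethanesulfonate, CC(C)(C)[Si](C)(C)OS(=O)(=O)C(F)(F)F
Why: Bulky-hydride reduction in which the C6 ketone is attacked from the open face syn to the one-carbon bridge C9 (the other face is blocked by the C1–C2 bridge) to give the axial 6R alcohol, the α-quaternary C2 ketone shielded by the C9 substituent is spared, and immediate silylation of the alkoxide prevents lactonisation onto the C3 ester.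

**Step 13**
Reactants: 21 6-(tert-butyldimethylsilyloxy)bicyclo[3.2.1]octan-2-one (5R,6R,8S,9R,10R)
Product: 22 2-oxabicyclo[3.3.1]nonan-3-one (C2 lactone carbonyl, ring O on C8) with 8-Me, 10-Me, 9-CH2SiMe2Ph, 6-OSi(t-Bu)Me2 and 5-C(CH3)2CO2Bn (5R,6R,8S,9R,10R)
Conditions: mCPBA, NaHCO3, CH2Cl2, rt
Reagents that add atoms: 3-chloroperbenzoic acid, OOC(=O)c1cccc(Cl)c1
Why: Baeyer–Villiger oxidation of the only remaining ketone, in which the tertiary bridgehead C8 migrates in preference to the C1 methylene and with retention, so oxygen enters between C2 and C8 and the lactone O–C8 bond has the 8S configuration.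

**Step 14**
Reactants: 22 lactone with 9-CH2SiMe2Ph (5R,6R,8S,9R,10R)
Product: 23 lactone with 9-CH2OH, 6-OSi(t-Bu)Me2 and 5-C(CH3)2CO2Bn (5R,6R,8S,9S,10R)
Conditions: KBr, AcOOH, NaOAc, AcOH, rt
Reagents that add atoms: peracetic acid, CC(=O)OO
Why: Fleming–Tamao oxidation, in which ipso-bromodesilylation removes the phenyl group from silicon and the peracid turns the C11–Si bond into C11–OH with no change elsewhere (the C9 descriptor changes only by priority).

**Step 15**
Reactants: 23 lactone with 9-CH2OH and benzyl ester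
Product: 24 lactone with 9-CH2OH, 6-OSi(t-Bu)Me2 and 5-C(CH3)2CO2H (5R,6R,8S,9S,10R)
Conditions: H2 (1 atm), Pd/C (10 wt%), EtOAc, rt
Reagents that add atoms: none
Why: Hydrogenolysis of the benzyl ester, done before any alkene is present, frees the C3 carboxylic acid so that later unmasking of the C6 hydroxyl meets a carboxylate and not an ester.

**Step 16**
Reactants: 24 lactone with 9-CH2OH and free C3 acid
Product: 25 lactone with 9-CHO, 6-OSi(t-Bu)Me2 and 5-C(CH3)2CO2H (5R,6R,8S,9R,10R)
Conditions: Dess–Martin periodinane, NaHCO3, CH2Cl2, 0 °C → rt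
Reagents that add atoms: none
Why: Dess–Martin oxidation of the primary alcohol to the C11 aldehyde under buffered conditions that tolerate the acid, the lactone and the silyl ether, with C9 keeping its more stable equatorial substituent.

**Step 17**
Reactants: 25 lactone with 9-CHO; 26 2-(trimethylsiloxy)buta-1,3-diene
Product: 27 lactone with 9-[(1S)-1-hydroxy-3-oxopent-4-en-1-yl], 6-OSi(t-Bu)Me2 and 5-C(CH3)2CO2H (5R,6R,8S,9S,10R,11S)
Conditions: BF3·OEt2, 26 (excess), CH2Cl2, −78 °C
Reagents that add atoms: none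
Why: Mukaiyama aldol addition of the enol silane of methyl vinyl ketone, expected to occur anti to the C9–C8 bond that carries the lactone oxygen (1,3-anti induction by a β-oxygen under a non-chelating Lewis acid), with the formyl hydrogen turned toward the lactone ring, which gives the 11S carbinol.

**Step 18**
Reactants: 27 β-hydroxy vinyl ketone
Product: 28 lactone with the complete side chain, 6-OSi(t-Bu)Me2 and 5-C(CH3)2CO2H (5R,6R,8S,9S,10R,11S,13R)
Conditions: MeMgBr (5 equiv), THF, −78 °C
Reagents that add atoms: methylmagnesium bromide, C[Mg]Br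
Why: Chelation-controlled Grignard addition to a β-hydroxy ketone, in which the magnesium alkoxide of O11 and the C13 carbonyl form a six-membered chelate with the C9 residue equatorial and methyl enters axially and 1,2 to the vinyl ketone, which gives the 11,13-syn diol with the 13R centre.

**Step 19**
Reactants: 28 6-O-silyl ether of the target
Product: 29 (5R,6R,8S,9S,10R,11S,13R)-6,11,13-trihydroxy-2,3-seco-labd-14-en-2,8-olid-3-oic acid (target)
Conditions: Bu4NF, AcOH (1:1), THF, 0 °C → rt; pH 5 work-up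
Reagents that add atoms: none
Why: Fluoride-mediated cleavage of the silyl ether under buffered, non-basic conditions, so that the freed C6 hydroxyl, which points at the lactone carbonyl, neither takes over the acyl group nor closes a γ-lactone with the C3 carboxylate.

**Compound list**

1 | 3-methylcyclopent-2-en-1-one | CC1=CC(=O)CC1 | starting material
2 | (1R)-3-methylcyclopent-2-en-1-ol | CC1=C[C@H](O)CC1 | intermediate
3 | bromoacetyl bromide | BrCC(Br)=O | starting material
4 | (1R)-3-methylcyclopent-2-en-1-yl bromoacetate | CC1=C[C@H](OC(=O)CBr)CC1 | intermediate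
5 | benzyl 2-methylpropanoate | CC(C)C(=O)OCc1ccccc1 | starting material
6 | 1-benzyl 4-[(1R)-3-methylcyclopent-2-en-1-yl] 2,2-dimethylbutanedioate | CC1=C[C@H](OC(=O)CC(C)(C)C(=O)OCc2ccccc2)CC1 | intermediate
7 | trimethylsilyl ketene acetal of 6 (enolised at C5) | CC1=C[C@H](OC(O[Si](C)(C)C)=CC(C)(C)C(=O)OCc2ccccc2)CC1 | intermediate
8 | trimethylsilyl ester of 9 (C5 epimers) | C[Si](C)(C)OC(=O)C(C(C)(C)C(=O)OCc1ccccc1)[C@@]1(C)CCC=C1 | intermediate
9 | 4-(benzyloxy)-3,3-dimethyl-2-[(1S)-1-methylcyclopent-2-en-1-yl]-4-oxobutanoic acid (C5 epimers) | OC(=O)C(C(C)(C)C(=O)OCc1ccccc1)[C@@]1(C)CCC=C1 | intermediate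
10 | acid chloride of 9 (C5 epimers) | ClC(=O)C(C(C)(C)C(=O)OCc1ccccc1)[C@@]1(C)CCC=C1 | intermediate
11 | benzyl 2,2-dimethyl-3-[(1S)-1-methylcyclopent-2-en-1-yl]-4-oxopentanoate (C5 epimers) | CC(=O)C(C(C)(C)C(=O)OCc1ccccc1)[C@@]1(C)CCC=C1 | intermediate
12 | benzyl 2,2-dimethyl-3-[(1S)-1-methyl-4-oxocyclopent-2-en-1-yl]-4-oxopentanoate (C5 epimers) | CC(=O)C(C(C)(C)C(=O)OCc1ccccc1)[C@@]1(C)CC(=O)C=C1 | intermediate
13 | benzyl 3-[(1R)-3-iodo-1-methyl-4-oxocyclopent-2-en-1-yl]-2,2-dimethyl-4-oxopentanoate (C5 epimers) | CC(=O)C(C(C)(C)C(=O)OCc1ccccc1)[C@@]1(C)CC(=O)C(I)=C1 | intermediate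
14 | benzyl 3-[(1S)-1,3-dimethyl-4-oxocyclopent-2-en-1-yl]-2,2-dimethyl-4-oxopentanoate (C5 epimers) | CC(=O)C(C(C)(C)C(=O)OCc1ccccc1)[C@@]1(C)CC(=O)C(C)=C1 | intermediate
15 | (chloromethyl)dimethylphenylsilane | ClC[Si](C)(C)c1ccccc1 | starting material
16 | benzyl 3-[(1R,2R)-2-[(dimethylphenylsilyl)methyl]-1,3-dimethyl-4-(trimethylsilyloxy)cyclopent-3-en-1-yl]-2,2-dimethyl-4-oxopentanoate (C5 epimers) | CC(=O)C(C(C)(C)C(=O)OCc1ccccc1)[C@@]1(C)CC(O[Si](C)(C)C)=C(C)[C@@H]1C[Si](C)(C)c1ccccc1 | intermediate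
17 | benzyl 3-[(1R,2R)-2-[(dimethylphenylsilyl)methyl]-1,3-dimethyl-4-(trimethylsilyloxy)cyclopent-3-en-1-yl]-2,2-dimethyl-4-(trimethylsilyloxy)pent-4-enoate (C5 epimers) | C=C(O[Si](C)(C)C)C(C(C)(C)C(=O)OCc1ccccc1)[C@@]1(C)CC(O[Si](C)(C)C)=C(C)[C@@H]1C[Si](C)(C)c1ccccc1 | intermediate
18 | bicyclo[3.2.1]octane-2,6-dione, 8-Me, 10-Me, 9-CH2SiMe2Ph, 5-C(CH3)2CO2Bn (8S,9R,10R; C5 epimers) | C[Si](C)(c1ccccc1)C[C@@H]1[C@]2(C)CC(=O)[C@@]1(C)CC(=O)C2C(C)(C)C(=O)OCc1ccccc1 | intermediate
19 | the same dione, 5R,8S,9R,10R | C[Si](C)(c1ccccc1)C[C@@H]1[C@]2(C)CC(=O)[C@@]1(C)CC(=O)[C@H]2C(C)(C)C(=O)OCc1ccccc1 | intermediate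
20 | 6-hydroxy-2-ketone from 19 (5R,6R,8S,9R,10R; formed as the lithium alkoxide) | C[Si](C)(c1ccccc1)C[C@@H]1[C@]2(C)CC(=O)[C@@]1(C)C[C@@H](O)[C@H]2C(C)(C)C(=O)OCc1ccccc1 | intermediate
21 | 6-(tert-butyldimethylsilyloxy)-2-ketone (5R,6R,8S,9R,10R) | C[Si](C)(c1ccccc1)C[C@@H]1[C@]2(C)CC(=O)[C@@]1(C)C[C@@H](O[Si](C)(C)C(C)(C)C)[C@H]2C(C)(C)C(=O)OCc1ccccc1 | intermediate
22 | 2,8-lactone (2-oxabicyclo[3.3.1]nonan-3-one) with 9-CH2SiMe2Ph, 6-OSi(t-Bu)Me2, benzyl ester (5R,6R,8S,9R,10R) | C[Si](C)(c1ccccc1)C[C@@H]1[C@]2(C)CC(=O)O[C@@]1(C)C[C@@H](O[Si](C)(C)C(C)(C)C)[C@H]2C(C)(C)C(=O)OCc1ccccc1 | intermediate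
23 | 2,8-lactone with 9-CH2OH, 6-OSi(t-Bu)Me2, benzyl ester (5R,6R,8S,9S,10R) | OC[C@@H]1[C@]2(C)CC(=O)O[C@@]1(C)C[C@@H](O[Si](C)(C)C(C)(C)C)[C@H]2C(C)(C)C(=O)OCc1ccccc1 | intermediate
24 | 2,8-lactone with 9-CH2OH, 6-OSi(t-Bu)Me2, free C3 acid (5R,6R,8S,9S,10R) | OC[C@@H]1[C@]2(C)CC(=O)O[C@@]1(C)C[C@@H](O[Si](C)(C)C(C)(C)C)[C@H]2C(C)(C)C(=O)O | intermediate
25 | 2,8-lactone with 9-CHO, 6-OSi(t-Bu)Me2, free C3 acid (5R,6R,8S,9R,10R) | O=C[C@@H]1[C@]2(C)CC(=O)O[C@@]1(C)C[C@@H](O[Si](C)(C)C(C)(C)C)[C@H]2C(C)(C)C(=O)O | intermediate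
26 | 2-(trimethylsiloxy)buta-1,3-diene | C=CC(=C)O[Si](C)(C)C | starting material
27 | 2,8-lactone with 9-[(1S)-1-hydroxy-3-oxopent-4-en-1-yl], 6-OSi(t-Bu)Me2, free C3 acid (5R,6R,8S,9S,10R,11S) | C=CC(=O)C[C@H](O)[C@@H]1[C@]2(C)CC(=O)O[C@@]1(C)C[C@@H](O[Si](C)(C)C(C)(C)C)[C@H]2C(C)(C)C(=O)O | intermediate
28 | 6-O-(tert-butyldimethylsilyl) ether of the target (5R,6R,8S,9S,10R,11S,13R) | C=C[C@](C)(O)C[C@H](O)[C@@H]1[C@]2(C)CC(=O)O[C@@]1(C)C[C@@H](O[Si](C)(C)C(C)(C)C)[C@H]2C(C)(C)C(=O)O | intermediate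
29 | (5R,6R,8S,9S,10R,11S,13R)-6,11,13-trihydroxy-2,3-seco-labd-14-en-2,8-olid-3-oic acid | C=C[C@](C)(O)C[C@H](O)[C@@H]1[C@]2(C)CC(=O)O[C@@]1(C)C[C@@H](O)[C@H]2C(C)(C)C(=O)O | target

**Step count and risks**

Total steps: 19. Longest linear sequence: 19 steps (1 → 29); the route is fully linear.

Steps most likely to fail:

Step 10 (oxidative ring closure). The C8 radical may be oxidised further to the cation and lose a proton, or be trapped by nitrate, before the crowded C7–C8 bond closes, and intermolecular coupling can compete. The fallback replaces electron-transfer coupling by carbenoid cyclopropanation and strain-release opening; it sets out from 14 and comes back at 18. The copper-catalysed addition of step 9 is run on 14 with Et3SiCl as the only trap and without the amide base, giving the triethylsilyl enol ether F1. LiN(SiMe3)2 and CF3CO2CH2CF3 acylate the methyl ketone to the trifluoroacetyl ketone F2, and MsN3/Et3N converts it by detrifluoroacetylative diazo transfer into the diazoketone F3. Rh2(OAc)4 in CH2Cl2 should effect intramolecular cyclopropanation of the enol ether, forming C7–C8 and C7–C2 in the siloxycyclopropane F4. Bu4NF then opens the donor–acceptor cyclopropane at the C2–C7 bond (the bond between the siloxy carbon and the carbon α to the C6 ketone) to give dione 18.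

Step 17 (aldol addition). Facial selectivity at C11 may be poor because the two quaternary neighbours of C9 differ little, and the β-hydroxy vinyl ketone can undergo retro-aldol or oxa-Michael closure. The fallback puts C11 under reagent control; it sets out from 25 and comes back at 27. Allylboration with (−)-Ipc2B(allyl), which should add to the Si face, gives the homoallylic alcohol F5. Ozonolysis (O3; Me2S) gives the β-hydroxy aldehyde F6, CH2=CHMgBr gives the allylic alcohol F7 (C13 epimers), and MnO2 oxidises only the allylic hydroxyl to the vinyl ketone 27.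

Step 18 (chelation-controlled methyl addition). 1,4-Addition to the vinyl ketone, weak 1,3-induction at C13, or acyl transfer from O8 to the C11 alkoxide may intervene. The fallback builds C13 by epoxidation and one-carbon homologation instead of by 1,3-induction; it sets out from 25 and comes back at 28. Allylboration with (−)-Ipc2B(2-methylallyl) gives the methallyl carbinol F8. Hydroxyl-directed epoxidation with VO(acac)2/t-BuOOH (or a catalyst-controlled variant) gives the epoxy alcohol F9. Dimethylsulfonium methylide (Me3S+ I−, n-BuLi) opens the epoxide at CH2 and eliminates to the tertiary allylic alcohol 28.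

**Further compounds**

F1 | step 10 | triethylsilyl enol ether analogue of 16 (C5 epimers) | CC(=O)C(C(C)(C)C(=O)OCc1ccccc1)[C@@]1(C)CC(O[Si](CC)(CC)CC)=C(C)[C@@H]1C[Si](C)(C)c1ccccc1
F2 | step 10 | trifluoroacetyl ketone from F1 (C5 epimers) | FC(F)(F)C(=O)CC(=O)C(C(C)(C)C(=O)OCc1ccccc1)[C@@]1(C)CC(O[Si](CC)(CC)CC)=C(C)[C@@H]1C[Si](C)(C)c1ccccc1
F3 | step 10 | diazoketone (C7 diazo; C5 epimers) | [N-]=[N+]=CC(=O)C(C(C)(C)C(=O)OCc1ccccc1)[C@@]1(C)CC(O[Si](CC)(CC)CC)=C(C)[C@@H]1C[Si](C)(C)c1ccccc1
F4 | step 10 | siloxycyclopropane (tricyclo[3.2.1.0(2,7)]octan-3-one type; cyclopropane C2–C7–C8; C5 epimers) | C[Si](C)(c1ccccc1)C[C@@H]1[C@]2(C)C[C@@]3(O[Si](CC)(CC)CC)[C@@H](C(=O)C2C(C)(C)C(=O)OCc2ccccc2)[C@@]13C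
F5 | step 17 | homoallylic alcohol (11S; allyl adduct of 25) | C=CC[C@H](O)[C@@H]1[C@]2(C)CC(=O)O[C@@]1(C)C[C@@H](O[Si](C)(C)C(C)(C)C)[C@H]2C(C)(C)C(=O)O
F6 | step 17 | β-hydroxy aldehyde (11S) | O=CC[C@H](O)[C@@H]1[C@]2(C)CC(=O)O[C@@]1(C)C[C@@H](O[Si](C)(C)C(C)(C)C)[C@H]2C(C)(C)C(=O)O
F7 | step 17 | allylic alcohol (11S; C13 epimers) | C=CC(O)C[C@H](O)[C@@H]1[C@]2(C)CC(=O)O[C@@]1(C)C[C@@H](O[Si](C)(C)C(C)(C)C)[C@H]2C(C)(C)C(=O)O
F8 | step 18 | methallyl carbinol (11S) | C=C(C)C[C@H](O)[C@@H]1[C@]2(C)CC(=O)O[C@@]1(C)C[C@@H](O[Si](C)(C)C(C)(C)C)[C@H]2C(C)(C)C(=O)O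
F9 | step 18 | epoxy alcohol (11S, C13 configured as in the target) | C[C@]1(CO1)C[C@H](O)[C@@H]2[C@]3(C)CC(=O)O[C@@]2(C)C[C@@H](O[Si](C)(C)C(C)(C)C)[C@H]3C(C)(C)C(=O)O
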